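**Plan**

1. Locants: lower decalin C1–C10 (ring A = C1–C5 and C10; ring B = C5–C10; C4 carries the methylidene, C5 and C10 are the ring fusion, C8 = CHMe, C9 = C(Me)CH2Ar); bridge C11 (on C5) and C12 (on C9'); upper decalin C1'–C10' (ring C = C1'–C5' and C10'; ring D = C5'–C10').
2. Retrosynthetic cuts: sulfate esters and aryl methyl ethers; C4=CH2 (Wittig); C5–C11, the bond joining the decalins (reductive alkylation of an enone); ring B at C7–C8 and C9–C10 (Diels–Alder); upper decalin at C9'–C12 (Claisen), C9'=C10' (aldol condensation) and C5'–C6' (conjugate addition).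
3. Enabling feature: ring B is a cyclohexane whose vicinal C8(H)Me / C9(Me)CH2Ar pair is flanked by C7 and C10, and C5 is α to C4. With C4 at the C–O/C=O level a C5=C6 alkene fits into ring B, which is then the cyclohexene of a [4+2] adduct of a ring A vinylcyclohexene (C10=C5–C6=C7) and an aryl-bearing enal (C8=C9).
4. Forward order: ring A diene 4 + enal 10 give ring B (step 7), then enone 15. Ring C enone 19 is extended by conjugate addition, ring D closes by aldol condensation, and a Claisen rearrangement leads to iodide 28. Then 15 + 28 create quaternary C5, followed by methylenation, demethylation and sulfation.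
5. Stereochemistry: a CBS-set C4 carbinol steers the Diels–Alder face; the E geometry of 10 and endo addition fix C8/C9/C10; the axial C9 methyl steers alkylation at C5 (cis-fused). C5' comes from asymmetric conjugate addition, C8' from thermodynamic control, C9' from chirality transfer from a CBS-set C1' carbinol.

Key step: step 7

Remark: the target is drawn as the free bis(hydrogen sulfate), so the last step ends with a cation exchange (H+ form) of the pyridinium salt; the acid should be kept cold or stored as a salt. Ar = 2,5-dimethoxyphenyl.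

**Ring A diene**

Step 1
Reactants: 1 2-iodocyclohex-2-en-1-one
Product: 2 (S)-2-iodocyclohex-2-en-1-ol
Conditions: (R)-Me-CBS oxazaborolidine [(R)-1-methyl-3,3-diphenyltetrahydro-1H,3H-pyrrolo[1,2-c][1,3,2]oxazaborole] (10 mol%), BH3·SMe2, THF, −20 °C; MeOH quench
Reagents that add atoms: none
Why: Corey–Bakshi–Shibata reduction in which the iodoalkenyl arm acts as the large group, so the (R)-catalyst should give the (S)-carbinol (future C4), the centre that later directs the cycloaddition.

Step 2
Reactants: 2 (S)-2-iodocyclohex-2-en-1-ol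
Product: 3 (S)-tert-butyl[(2-iodocyclohex-2-en-1-yl)oxy]dimethylsilane
Conditions: TBSCl, imidazole, DMF, 25 °C
Reagents that add atoms: tert-butyldimethylsilyl chloride, CC(C)(C)[Si](C)(C)Cl
Why: Routine silylation of a secondary allylic alcohol; the bulky silyl ether is the facial control element of step 7.

Step 3
Reactants: 3 (S)-tert-butyl[(2-iodocyclohex-2-en-1-yl)oxy]dimethylsilane
Product: 4 (S)-tert-butyl[(2-ethenylcyclohex-2-en-1-yl)oxy]dimethylsilane
Conditions: tributyl(vinyl)stannane, Pd(PPh3)4 (5 mol%), CuI (10 mol%), CsF, DMF, 45 °C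
Reagents that add atoms: tributyl(vinyl)stannane, C=C[Sn](CCCC)(CCCC)CCCC
Why: Stille coupling of an alkenyl iodide with a vinylstannane should give the semicyclic 1,3-diene without touching the allylic stereocentre.

**Aryl-bearing dienophile**

Step 4
Reactants: 5 2-(bromomethyl)-1,4-dimethoxybenzene
Product: 8 ethyl (E)-2-[(2,5-dimethoxyphenyl)methyl]but-2-enoate, via phosphonium bromide 6 (not isolated), via alkylated ylide 7 (not isolated)
Conditions: Ph3P=CHCO2Et, toluene, 80 °C; aq. NaOH, CH2Cl2, 25 °C; then CH3CHO, CH2Cl2, 40 °C (sealed)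
Reagents that add atoms: ethyl (triphenylphosphoranylidene)acetate, CCOC(=O)C=P(c1ccccc1)(c1ccccc1)c1ccccc1; acetaldehyde, CC=O
Why: C-benzylation of the stabilised ylide followed by Wittig olefination with acetaldehyde; α-substituted stabilised ylides should place the ester trans to the new methyl group, which is the geometry needed to put C8-methyl cis to C9-arylmethyl.

Step 5
Reactants: 8 ethyl (E)-2-[(2,5-dimethoxyphenyl)methyl]but-2-enoate
Product: 9 (E)-2-[(2,5-dimethoxyphenyl)methyl]but-2-en-1-ol
Conditions: i-Bu2AlH (2.2 equiv), CH2Cl2, −78 °C; aq. potassium sodium tartrate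
Reagents that add atoms: none
Why: 1,2-Reduction of an enoate to the allylic alcohol by i-Bu2AlH leaves the trisubstituted alkene and its geometry intact.

Step 6
Reactants: 9 (E)-2-[(2,5-dimethoxyphenyl)methyl]but-2-en-1-ol
Product: 10 (E)-2-[(2,5-dimethoxyphenyl)methyl]but-2-enal
Conditions: MnO2 (activated, excess), CH2Cl2, 25 °C
Reagents that add atoms: none
Why: Selective MnO2 oxidation of a primary allylic alcohol should give the enal without E/Z isomerisation.

**Ring B by cycloaddition, then enone 15**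

Step 7
Reactants: 4 (S)-tert-butyl[(2-ethenylcyclohex-2-en-1-yl)oxy]dimethylsilane; 10 (E)-2-[(2,5-dimethoxyphenyl)methyl]but-2-enal
Product: 11 (1R,2S,5S,8aS)-5-[(tert-butyldimethylsilyl)oxy]-1-[(2,5-dimethoxyphenyl)methyl]-2-methyl-1,2,3,5,6,7,8,8a-octahydronaphthalene-1-carbaldehyde
Conditions: Me2AlCl (1.2 equiv), CH2Cl2, −78 → −30 °C; aq. NaHCO3
Reagents that add atoms: none
Why: The aluminium-bound s-trans enal and the s-cis diene should combine in a concerted but asynchronous [4+2] cycloaddition in which the unsubstituted vinyl terminus C7 bonds first to the β-carbon C8; the closest known reaction type is the Lewis-acid-promoted intermolecular Diels–Alder reaction of 1-vinylcyclohexene-type dienes with α,β-disubstituted enals such as tiglic aldehyde. Ring B is closed by the cycloaddition itself (intermolecular, suprafacial on both partners), which forms C7–C8 and C9–C10 and leaves the C5=C6 alkene. C8 and C9 emerge with methyl cis to arylmethyl because the E geometry of 10 is transferred suprafacially. C10 is set relative to C9 by endo placement of the complexed formyl group under C5/C6 with the bulkier arylmethyl group outside, which puts the formyl group trans to C10–H. The absolute sense of all three centres comes from C4, whose silyloxy group is held pseudoaxial by A(1,2) strain with the vinyl group and screens its own face. The step needs "ortho" regiochemistry (secured by the larger HOMO coefficient at unsubstituted C7 and by the C4–O inductive effect, which disfavours charge at C5), endo over exo addition, and attack anti to the silyloxy group.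

Step 8
Reactants: 11 Diels–Alder adduct (carbaldehyde)
Product: 13 tert-butyl({(1S,4aR,5S,6S)-5-[(2,5-dimethoxyphenyl)methyl]-5,6-dimethyl-1,2,3,4,4a,5,6,7-octahydronaphthalen-1-yl}oxy)dimethylsilane, via hydrazone 12 (not isolated)
Conditions: N2H4·H2O, EtOH, 80 °C; solvent exchange; KOtBu, DMSO, 25 °C
Reagents that add atoms: none
Why: Wolff–Kishner reduction through the preformed hydrazone at room temperature should turn the non-enolisable neopentyl formyl group into the C9 methyl group while the silyl ether, the alkene and the aryl ethers survive.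

Step 9
Reactants: 13 silyl ether with C9 methyl
Product: 14 (1S,4aR,5S,6S)-5-[(2,5-dimethoxyphenyl)methyl]-5,6-dimethyl-1,2,3,4,4a,5,6,7-octahydronaphthalen-1-ol
Conditions: Bu4NF, THF, 25 °C
Reagents that add atoms: none
Why: Fluoride cleavage of the silyl ether frees the C4 allylic alcohol under conditions inert to everything else.

Step 10
Reactants: 14 allylic alcohol
Product: 15 (4aR,5S,6S)-5-[(2,5-dimethoxyphenyl)methyl]-5,6-dimethyl-3,4,4a,5,6,7-hexahydronaphthalen-1(2H)-one
Conditions: Dess–Martin periodinane, CH2Cl2, 25 °C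
Reagents that add atoms: none
Why: Dess–Martin oxidation should give the C4 ketone conjugated with the C5=C6 alkene; C10 is not epimerisable because it sits on the α-carbon of the enone and not on a vinylogous position.

**Upper decalin iodide**

Step 11
Reactants: 16 3-acetyl-3-methyloxolan-2-one
Product: 17 5-bromo-3-methylpentan-2-one
Conditions: 48% aq. HBr, 100 °C
Reagents that add atoms: hydrogen bromide, Br
Why: Acidic ring opening of the lactone by bromide and decarboxylation of the resulting β-keto acid, the standard route from α-acyl butyrolactones to γ-halo ketones.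

Step 12
Reactants: 17 5-bromo-3-methylpentan-2-one
Product: 18 2-(4-bromobutan-2-yl)-2-methyl-1,3-dioxolane
Conditions: ethylene glycol, TsOH (cat.), benzene, reflux (water separator)
Reagents that add atoms: ethane-1,2-diol, OCCO
Why: Ketalisation masks the ketone so that the bromide can be converted into a Grignard reagent.

Step 13
Reactants: 18 2-(4-bromobutan-2-yl)-2-methyl-1,3-dioxolane; 19 4,4-dimethylcyclohex-2-en-1-one
Product: 21 (3R)-4,4-dimethyl-3-[3-(2-methyl-1,3-dioxolan-2-yl)butyl]cyclohexan-1-one (both epimers at the side-chain CHMe), via Grignard reagent 20 (not isolated)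
Conditions: Mg, Et2O, 35 °C; then 19, CuBr·SMe2 (5 mol%), (R)-1-[(S)-2-(diphenylphosphino)ferrocenyl]ethyldicyclohexylphosphine (6 mol%, antipode chosen for the 3R ketone), t-BuOMe, −75 °C; aq. NH4Cl
Reagents that add atoms: none
Why: Copper/ferrocenyl-diphosphine-catalysed asymmetric conjugate addition of a primary Grignard reagent to a cyclohexenone, with the ligand-bound copper selecting the enone face, should set C5' next to the gem-dimethyl carbon.

Step 14
Reactants: 21 ketal ketone
Product: 23 (4aS,7S)-4,4,7,8-tetramethyl-3,4,4a,5,6,7-hexahydronaphthalen-1(2H)-one, via diketone 22 (not isolated)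
Conditions: 1 M HCl, THF, 25 °C; then KOH, MeOH, 65 °C
Reagents that add atoms: none
Why: Ketal hydrolysis and intramolecular aldol condensation of the 1,7-diketone (the mode of nonane-2,8-dione giving 1-acetyl-2-methylcyclohexene) should close ring D, since only attack of C10' on the methyl ketone can dehydrate into conjugation; C8' should equilibrate through the dienolate to the epimer with a pseudoaxial methyl group (relief of A(1,2) strain with the C9' methyl), which is 8'S, and any minor epimer would be separated and re-equilibrated.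

Step 15
Reactants: 23 bicyclic enone
Product: 24 (1S,4aS,7S)-4,4,7,8-tetramethyl-1,2,3,4,4a,5,6,7-octahydronaphthalen-1-ol
Conditions: (R)-Me-CBS oxazaborolidine (20 mol%), BH3·SMe2, toluene, −30 °C; MeOH quench
Reagents that add atoms: none
Why: Corey–Bakshi–Shibata 1,2-reduction with the alkenyl arm as the large group should give the (1S) axial carbinol, a sense matched with equatorial hydride approach to ring C.

Step 16
Reactants: 24 allylic alcohol
Product: 26 ethyl 2-[(1R,2S,4aS)-1,2,5,5-tetramethyl-1,2,3,4,4a,5,6,7-octahydronaphthalen-1-yl]acetate, via ketene acetal 25 (not isolated)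
Conditions: CH3C(OEt)3, EtCO2H (cat.), xylene, 140 °C (EtOH distilled off)
Reagents that add atoms: triethyl orthoacetate, CC(OCC)(OCC)OCC
Why: Johnson–Claisen rearrangement through a chair transition state transfers chirality suprafacially from the axial C1'–O bond to C9', anti to the pseudoaxial C8' methyl, creating the quaternary centre with its two-carbon arm and moving the alkene to C1'=C10'.

Step 17
Reactants: 26 ester
Product: 27 2-[(1R,2S,4aS)-1,2,5,5-tetramethyl-1,2,3,4,4a,5,6,7-octahydronaphthalen-1-yl]ethan-1-ol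
Conditions: LiAlH4, THF, 0 °C
Reagents that add atoms: none
Why: Standard hydride reduction of an ester; the isolated trisubstituted alkene is inert.

Step 18
Reactants: 27 primary alcohol
Product: 28 (1R,2S,4aS)-1-(2-iodoethyl)-1,2,5,5-tetramethyl-1,2,3,4,4a,5,6,7-octahydronaphthalene
Conditions: I2, PPh3, imidazole, CH2Cl2, 0 → 25 °C
Reagents that add atoms: iodine, II
Why: Appel-type iodination of an unhindered primary alcohol (the branching is γ to the leaving group) gives an SN2-competent electrophile.

**Union and completion**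

Step 19
Reactants: 15 lower enone; 28 upper iodide
Product: 30 (4aR,5S,6S,8aR)-5-[(2,5-dimethoxyphenyl)methyl]-5,6-dimethyl-8a-{2-[(1R,2S,4aS)-1,2,5,5-tetramethyl-1,2,3,4,4a,5,6,7-octahydronaphthalen-1-yl]ethyl}-3,4,4a,5,6,7,8,8a-octahydronaphthalen-1(2H)-one, via lithium enolate 29 (not isolated)
Conditions: Li (2.2 equiv), liquid NH3/THF, t-BuOH (1 equiv), −78 °C; isoprene; NH3 removed; 28, HMPA, THF, −40 → 25 °C
Reagents that add atoms: none
Why: Birch-type reductive alkylation: dissolving-metal reduction protonates C6 and gives the C4(OLi)=C5 enolate regiospecifically, and C-alkylation by the primary iodide should occur on the face opposite the axial C9 methyl group, that is cis to C10–H, giving the cis-fused decalin with quaternary C5; the aryl ethers are not reduced with this limited amount of lithium and proton donor.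

Step 20
Reactants: 30 ketone
Product: 31 2-{[(1S,2S,4aR,8aR)-1,2-dimethyl-5-methylidene-4a-{2-[(1R,2S,4aS)-1,2,5,5-tetramethyl-1,2,3,4,4a,5,6,7-octahydronaphthalen-1-yl]ethyl}decahydronaphthalen-1-yl]methyl}-1,4-dimethoxybenzene
Conditions: Ph3PCH3Br, KOtBu, toluene, 90 °C
Reagents that add atoms: methyltriphenylphosphonium bromide, C[P+](c1ccccc1)(c1ccccc1)c1ccccc1.[Br-]
Why: Wittig methylenation with excess salt-free ylide at elevated temperature is the usual answer to a ketone flanked by a quaternary carbon and installs the exocyclic C4 methylidene.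

Step 21
Reactants: 31 dimethyl ether
Product: 32 2-{[(1S,2S,4aR,8aR)-1,2-dimethyl-5-methylidene-4a-{2-[(1R,2S,4aS)-1,2,5,5-tetramethyl-1,2,3,4,4a,5,6,7-octahydronaphthalen-1-yl]ethyl}decahydronaphthalen-1-yl]methyl}benzene-1,4-diol
Conditions: NaSEt (excess), DMF, 150 °C, argon; aq. NH4Cl
Reagents that add atoms: none
Why: Thiolate SN2 demethylation of both aryl methyl ethers is non-acidic, so the acid-sensitive exocyclic alkene and the trisubstituted alkene should not migrate.

Step 22
Reactants: 32 hydroquinone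
Product: 33 target CNP0439949.2, the 1,4-phenylene bis(hydrogen sulfate) of 32
Conditions: SO3·pyridine (excess), pyridine, 50 °C; then sulfonic acid resin (H+ form), 0 °C
Reagents that add atoms: sulfur trioxide pyridine complex, O=S(=O)=O.c1ccncc1
Why: O-Sulfation of both phenols with the mild SO3·pyridine complex does not affect the alkenes, and cold cation exchange delivers the free acid as drawn.

**Compound list**

1 | 2-iodocyclohex-2-en-1-one | O=C1CCCC=C1I | starting material
2 | (S)-2-iodocyclohex-2-en-1-ol | IC1=CCCC[C@@H]1O | intermediate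
3 | (S)-tert-butyl[(2-iodocyclohex-2-en-1-yl)oxy]dimethylsilane | IC1=CCCC[C@@H]1O[Si](C)(C)C(C)(C)C | intermediate
4 | (S)-tert-butyl[(2-ethenylcyclohex-2-en-1-yl)oxy]dimethylsilane | C=CC1=CCCC[C@@H]1O[Si](C)(C)C(C)(C)C | intermediate
5 | 2-(bromomethyl)-1,4-dimethoxybenzene | BrCc1cc(OC)ccc1OC | starting material
6 | [3-(2,5-dimethoxyphenyl)-1-ethoxy-1-oxopropan-2-yl]triphenylphosphonium bromide | CCOC(=O)C(Cc1cc(OC)ccc1OC)[P+](c1ccccc1)(c1ccccc1)c1ccccc1.[Br-] | intermediate
7 | ethyl 3-(2,5-dimethoxyphenyl)-2-(triphenylphosphoranylidene)propanoate | CCOC(=O)C(Cc1cc(OC)ccc1OC)=P(c1ccccc1)(c1ccccc1)c1ccccc1 | intermediate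
8 | ethyl (E)-2-[(2,5-dimethoxyphenyl)methyl]but-2-enoate | C/C=C(/C(=O)OCC)Cc1cc(OC)ccc1OC | intermediate
9 | (E)-2-[(2,5-dimethoxyphenyl)methyl]but-2-en-1-ol | C/C=C(/CO)Cc1cc(OC)ccc1OC | intermediate
10 | (E)-2-[(2,5-dimethoxyphenyl)methyl]but-2-enal | C/C=C(/C=O)Cc1cc(OC)ccc1OC | intermediate
11 | (1R,2S,5S,8aS)-5-[(tert-butyldimethylsilyl)oxy]-1-[(2,5-dimethoxyphenyl)methyl]-2-methyl-1,2,3,5,6,7,8,8a-octahydronaphthalene-1-carbaldehyde | CC(C)(C)[Si](C)(C)O[C@H]1CCC[C@H]2C1=CC[C@H](C)[C@]2(C=O)Cc1cc(OC)ccc1OC | intermediate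
12 | hydrazone of 11 at the formyl group | CC(C)(C)[Si](C)(C)O[C@H]1CCC[C@H]2C1=CC[C@H](C)[C@]2(C=NN)Cc1cc(OC)ccc1OC | intermediate
13 | tert-butyl({(1S,4aR,5S,6S)-5-[(2,5-dimethoxyphenyl)methyl]-5,6-dimethyl-1,2,3,4,4a,5,6,7-octahydronaphthalen-1-yl}oxy)dimethylsilane | CC(C)(C)[Si](C)(C)O[C@H]1CCC[C@H]2C1=CC[C@H](C)[C@]2(C)Cc1cc(OC)ccc1OC | intermediate
14 | (1S,4aR,5S,6S)-5-[(2,5-dimethoxyphenyl)methyl]-5,6-dimethyl-1,2,3,4,4a,5,6,7-octahydronaphthalen-1-ol | O[C@H]1CCC[C@H]2C1=CC[C@H](C)[C@]2(C)Cc1cc(OC)ccc1OC | intermediate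
15 | (4aR,5S,6S)-5-[(2,5-dimethoxyphenyl)methyl]-5,6-dimethyl-3,4,4a,5,6,7-hexahydronaphthalen-1(2H)-one | O=C1CCC[C@H]2C1=CC[C@H](C)[C@]2(C)Cc1cc(OC)ccc1OC | intermediate
16 | 3-acetyl-3-methyloxolan-2-one (α-acetyl-α-methyl-γ-butyrolactone) | CC(=O)C1(C)CCOC1=O | starting material
17 | 5-bromo-3-methylpentan-2-one | CC(=O)C(C)CCBr | intermediate
18 | 2-(4-bromobutan-2-yl)-2-methyl-1,3-dioxolane | CC(CCBr)C1(C)OCCO1 | intermediate
19 | 4,4-dimethylcyclohex-2-en-1-one | O=C1C=CC(C)(C)CC1 | starting material
20 | [3-(2-methyl-1,3-dioxolan-2-yl)butyl]magnesium bromide | CC(CC[Mg]Br)C1(C)OCCO1 | intermediate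
21 | (3R)-4,4-dimethyl-3-[3-(2-methyl-1,3-dioxolan-2-yl)butyl]cyclohexan-1-one (both epimers at the side-chain CHMe) | O=C1CCC(C)(C)[C@@H](C1)CCC(C)C1(C)OCCO1 | intermediate
22 | (3R)-4,4-dimethyl-3-(3-methyl-4-oxopentyl)cyclohexan-1-one (both epimers at the side-chain CHMe) | O=C1CCC(C)(C)[C@@H](C1)CCC(C)C(C)=O | intermediate
23 | (4aS,7S)-4,4,7,8-tetramethyl-3,4,4a,5,6,7-hexahydronaphthalen-1(2H)-one | CC1=C2C(=O)CCC(C)(C)[C@@H]2CC[C@@H]1C | intermediate
24 | (1S,4aS,7S)-4,4,7,8-tetramethyl-1,2,3,4,4a,5,6,7-octahydronaphthalen-1-ol | CC1=C2[C@@H](O)CCC(C)(C)[C@@H]2CC[C@@H]1C | intermediate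
25 | 1-ethoxyethenyl ether of 24 (mixed ketene acetal) | CC1=C2[C@@H](OC(=C)OCC)CCC(C)(C)[C@@H]2CC[C@@H]1C | intermediate
26 | ethyl 2-[(1R,2S,4aS)-1,2,5,5-tetramethyl-1,2,3,4,4a,5,6,7-octahydronaphthalen-1-yl]acetate | CCOC(=O)C[C@@]1(C)C2=CCCC(C)(C)[C@@H]2CC[C@@H]1C | intermediate
27 | 2-[(1R,2S,4aS)-1,2,5,5-tetramethyl-1,2,3,4,4a,5,6,7-octahydronaphthalen-1-yl]ethan-1-ol | OCC[C@@]1(C)C2=CCCC(C)(C)[C@@H]2CC[C@@H]1C | intermediate
28 | (1R,2S,4aS)-1-(2-iodoethyl)-1,2,5,5-tetramethyl-1,2,3,4,4a,5,6,7-octahydronaphthalene | ICC[C@@]1(C)C2=CCCC(C)(C)[C@@H]2CC[C@@H]1C | intermediate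
29 | lithium enolate from 1,4-reduction of 15 (OLi on C4, C4=C5, C6 = CH2) | [Li]OC1CCC[C@H]2C=1CC[C@H](C)[C@]2(C)Cc1cc(OC)ccc1OC | intermediate
30 | (4aR,5S,6S,8aR)-5-[(2,5-dimethoxyphenyl)methyl]-5,6-dimethyl-8a-{2-[(1R,2S,4aS)-1,2,5,5-tetramethyl-1,2,3,4,4a,5,6,7-octahydronaphthalen-1-yl]ethyl}-3,4,4a,5,6,7,8,8a-octahydronaphthalen-1(2H)-one | O=C1CCC[C@H]2[C@]1(CC[C@@]1(C)C3=CCCC(C)(C)[C@@H]3CC[C@@H]1C)CC[C@H](C)[C@]2(C)Cc1cc(OC)ccc1OC | intermediate
31 | 2-{[(1S,2S,4aR,8aR)-1,2-dimethyl-5-methylidene-4a-{2-[(1R,2S,4aS)-1,2,5,5-tetramethyl-1,2,3,4,4a,5,6,7-octahydronaphthalen-1-yl]ethyl}decahydronaphthalen-1-yl]methyl}-1,4-dimethoxybenzene | C=C1CCC[C@H]2[C@]1(CC[C@@]1(C)C3=CCCC(C)(C)[C@@H]3CC[C@@H]1C)CC[C@H](C)[C@]2(C)Cc1cc(OC)ccc1OC | intermediate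
32 | 2-{[(1S,2S,4aR,8aR)-1,2-dimethyl-5-methylidene-4a-{2-[(1R,2S,4aS)-1,2,5,5-tetramethyl-1,2,3,4,4a,5,6,7-octahydronaphthalen-1-yl]ethyl}decahydronaphthalen-1-yl]methyl}benzene-1,4-diol | C=C1CCC[C@H]2[C@]1(CC[C@@]1(C)C3=CCCC(C)(C)[C@@H]3CC[C@@H]1C)CC[C@H](C)[C@]2(C)Cc1cc(O)ccc1O | intermediate
33 | CNP0439949.2, the 1,4-phenylene bis(hydrogen sulfate) of 32 | C=C1CCC[C@H]2[C@]1(CC[C@@]1(C)C3=CCCC(C)(C)[C@@H]3CC[C@@H]1C)CC[C@H](C)[C@]2(C)Cc1cc(OS(=O)(=O)O)ccc1OS(=O)(=O)O | target

**Step count and risks**

Total steps: 22. Longest linear sequence: 12 steps (16 to 33, steps 11–18 and 19–22).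

Steps most likely to fail:

Step 7. The stoichiometric aluminium Lewis acid may ionise or oligomerise the allylic silyloxy diene before it cycloadds, and endo/exo or facial discrimination may be eroded. The fallback replaces the neutral enal by a cationic 2π partner (ionic Diels–Alder). It sets out from 10, which is converted with 1,2-bis(trimethylsilyloxy)ethane and catalytic Me3SiOTf (CH2Cl2, −78 °C) into its ethylene acetal, 2-[(E)-1-(2,5-dimethoxyphenyl)but-2-en-2-yl]-1,3-dioxolane F1. With catalytic Me3SiOTf at −78 °C, F1 ionises reversibly to an O-alkylated enal cation that should add to diene 4 at low temperature with strict endo preference, giving the adduct acetal F2. Mild hydrolysis (pyridinium p-toluenesulfonate, wet acetone) returns to the route at 11.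

Step 19. C-alkylation of the hindered tetrasubstituted enolate by an unactivated iodide may be slow, so that proton exchange scrambles the enolate, O-alkylation competes, or the iodide eliminates. The fallback forms the C5–C11 bond by an aldol reaction and removes the extra oxygen afterwards. It sets out from 27, which is oxidised (Dess–Martin periodinane) to 2-[(1R,2S,4aS)-1,2,5,5-tetramethyl-1,2,3,4,4a,5,6,7-octahydronaphthalen-1-yl]acetaldehyde F3. Enolate 29 is generated from 15 as in step 19, transmetalated with ZnCl2 and treated with F3 at −78 °C to give the β-hydroxy ketone F4 (aldehydes react far faster than iodides; same facial control at C5). 1,1'-Thiocarbonyldiimidazole converts F4 into the O-thiocarbonylimidazolide F5, and Barton–McCombie deoxygenation (Bu3SnH, AIBN, toluene, 90 °C) returns to the route at 30.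

Step 16. Thermal elimination of the axial allylic orthoester or ketene acetal to a diene may outrun a rearrangement that has to build a quaternary carbon. The fallback replaces the sigmatropic step by a copper-mediated anti-SN2' allylic substitution. It sets out from 24, which undergoes Mitsunobu esterification with pyridine-2-carboxylic acid (PPh3, diisopropyl azodicarboxylate) with inversion at C1' to give the picolinate F6. Vinylmagnesium bromide with CuBr·SMe2 should then attack C9' anti to the leaving group, giving (1R,2S,4aS)-1-ethenyl-1,2,5,5-tetramethyl-1,2,3,4,4a,5,6,7-octahydronaphthalene F7 with the alkene transposed to C1'=C10'. Hydroboration of the monosubstituted alkene only (9-BBN, then H2O2/NaOH) returns to the route at 27.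

**Further compounds**

F1 | step 7 | 2-[(E)-1-(2,5-dimethoxyphenyl)but-2-en-2-yl]-1,3-dioxolane | C/C=C(/C1OCCO1)Cc1cc(OC)ccc1OC
F2 | step 7 | ethylene acetal of 11 at the formyl group | CC(C)(C)[Si](C)(C)O[C@H]1CCC[C@H]2C1=CC[C@H](C)[C@]2(C1OCCO1)Cc1cc(OC)ccc1OC
F3 | step 19 | 2-[(1R,2S,4aS)-1,2,5,5-tetramethyl-1,2,3,4,4a,5,6,7-octahydronaphthalen-1-yl]acetaldehyde | O=CC[C@@]1(C)C2=CCCC(C)(C)[C@@H]2CC[C@@H]1C
F4 | step 19 | 11-hydroxy derivative of 30 (aldol adduct, carbinol epimers) | O=C1CCC[C@H]2[C@]1(C(O)C[C@@]1(C)C3=CCCC(C)(C)[C@@H]3CC[C@@H]1C)CC[C@H](C)[C@]2(C)Cc1cc(OC)ccc1OC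
F5 | step 19 | O-(imidazol-1-ylthiocarbonyl) derivative of F4 | O=C1CCC[C@H]2[C@]1(C(OC(=S)n4ccnc4)C[C@@]1(C)C3=CCCC(C)(C)[C@@H]3CC[C@@H]1C)CC[C@H](C)[C@]2(C)Cc1cc(OC)ccc1OC
F6 | step 16 | (1R,4aS,7S)-4,4,7,8-tetramethyl-1,2,3,4,4a,5,6,7-octahydronaphthalen-1-yl pyridine-2-carboxylate | CC1=C2[C@H](OC(=O)c3ccccn3)CCC(C)(C)[C@@H]2CC[C@@H]1C
F7 | step 16 | (1R,2S,4aS)-1-ethenyl-1,2,5,5-tetramethyl-1,2,3,4,4a,5,6,7-octahydronaphthalene | C=C[C@@]1(C)C2=CCCC(C)(C)[C@@H]2CC[C@@H]1C
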